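**Plan**

- Numbering follows azulene (C1–C8, C3a, C8a): C8 is the ketone, C6=C7 the enone alkene, C4 the ester carbinol, C3 the tertiary carbinol, C8a the methyl-bearing ring-fusion carbon. Cuts, in retrosynthetic order: aryl ester C–O; the C7–C8 bond of the seven-membered ring; C3–isopropyl; C3a–C4 (aldol); the alkenyl precursor of C8 on C8a.
- Enabling feature: C8 sits on the quaternary C8a, so a C8 aldehyde cannot enolize. The C6(Me)=C7 enone alkene can be moved back to an exocyclic C6 methylidene, a 2-substituted allyl unit whose terminal carbon C7 is nucleophilic. A bare aldehyde and a bare methallyl group therefore close the seven-membered ring by an intramolecular carbonyl-ene reaction, with no activating group.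
- Forward order: the five-membered ring comes from 3-methylcyclopent-2-en-1-one; C8a by asymmetric conjugate addition; the alkenyl group is degraded to a C8 acetal; aldol at C3a; isopropyl addition at C3; esterification at C4; the seven-membered ring is closed last, then oxidized and isomerized to the enone.
- Stereochemistry: C8a from the chiral copper catalyst; C3a from enolate attack anti to the C8 acetal; C4 from a syn-selective titanium aldol; C3 from addition anti to the C3a side chain; the C8 carbinol made in the ring closure is erased by oxidation.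

Key step: step 12

Remark: 24 is carried as both C8 carbinol epimers (that centre is left open in its SMILES) because step 13 removes it; in step 1 the ligand enantiomer is the one that gives the S ketone.

**Route**

Step 1
Reactants: 1 3-methylcyclopent-2-en-1-one; 2 ethynyltrimethylsilane
Product: 5 (S)-3-methyl-3-[1-(trimethylsilyl)ethenyl]cyclopentan-1-one, via silylvinylalane 3 (not isolated), via aluminium enolate 4 (not isolated)
Conditions: 2, iBu2AlH, hexane, 55 °C; then 1, Cu(OTf)2 (5 mol%), chiral sulfonate-bearing imidazolinium salt (carbene ligand precursor, 5 mol%), THF, −78 to −30 °C; aq. potassium sodium tartrate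
Reagents that add atoms: none
Why: copper-catalysed asymmetric conjugate addition of an α-silyl vinylaluminium reagent (from hydroalumination of 2) to a β-substituted cyclopentenone is an established route to vinyl-bearing quaternary centres, the chiral carbene–copper complex choosing the enone face and so setting C8a, while the alkenyl group transfers in preference to isobutyl.

Step 2
Reactants: 5 (S)-3-methyl-3-[1-(trimethylsilyl)ethenyl]cyclopentan-1-one
Product: 6 (S)-3-ethenyl-3-methylcyclopentan-1-one
Conditions: CF3CO2H, CH2Cl2, 0 °C to rt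
Reagents that add atoms: none
Why: acid-mediated protodesilylation of the vinylsilane removes the silyl group without touching the quaternary centre and leaves a plain vinyl group for oxidative cleavage.

Step 3
Reactants: 6 (S)-3-ethenyl-3-methylcyclopentan-1-one
Product: 8 (S)-3-(dimethoxymethyl)-3-methylcyclopentan-1-one, via keto aldehyde 7 (not isolated)
Conditions: O3, CH2Cl2/MeOH, −78 °C; Me2S, −78 °C to rt; then HC(OMe)3, CeCl3·7H2O (cat.), MeOH, rt
Reagents that add atoms: trimethyl orthoformate, COC(OC)OC
Why: ozonolysis of the only alkene gives the C8 aldehyde, and lanthanide-catalysed acetalization converts an aldehyde to its dimethyl acetal chemoselectively beside a ketone, which installs a branched, base-stable C8 group next to the future enolate carbon.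

Step 4
Reactants: 8 (S)-3-(dimethoxymethyl)-3-methylcyclopentan-1-one
Product: 10 (R)-4-(dimethoxymethyl)-4-methylcyclopent-2-en-1-one, via lithium enolate 9 (not isolated)
Conditions: LiN(iPr)2, THF, −78 °C; then PhS(Cl)=NtBu, −78 °C
Reagents that add atoms: none
Why: Mukaiyama dehydrogenation of the kinetic enolate, which forms on the methylene remote from the quaternary carbon, gives the enone, so that the only acidic position left is the CH2 between the carbonyl and the quaternary carbon (future C3a).

Step 5
Reactants: 11 3-methylbut-3-en-1-ol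
Product: 12 3-methylbut-3-enal
Conditions: Dess–Martin periodinane, NaHCO3, CH2Cl2, 0 °C; used at once as a cold solution
Reagents that add atoms: none
Why: buffered Dess–Martin oxidation gives the β,γ-unsaturated aldehyde under conditions mild enough to keep the alkene out of conjugation.

Step 6
Reactants: 10 (R)-4-(dimethoxymethyl)-4-methylcyclopent-2-en-1-one; 12 3-methylbut-3-enal
Product: 15 (4S,5S)-4-(dimethoxymethyl)-5-[(1R)-1-hydroxy-3-methylbut-3-en-1-yl]-4-methylcyclopent-2-en-1-one, via lithium dienolate 13 (not isolated), via titanium dienolate 14 (not isolated)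
Conditions: LiN(iPr)2, THF, −78 °C; ClTi(OiPr)3, −78 to −40 °C; 12, −78 °C; aq. NH4Cl
Reagents that add atoms: none
Why: α'-deprotonation and transmetalation give a triisopropoxytitanium enolate, a class that undergoes syn-selective aldol addition whatever the enolate geometry and is weakly basic enough to spare the enolizable aldehyde; the aldehyde should approach C3a anti to the dimethoxymethyl group on the neighbouring quaternary carbon, and the syn topology sets the C4 carbinol.

Step 7
Reactants: 15 (4S,5S)-4-(dimethoxymethyl)-5-[(1R)-1-hydroxy-3-methylbut-3-en-1-yl]-4-methylcyclopent-2-en-1-one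
Product: 16 (2S,3S)-3-(dimethoxymethyl)-2-[(1R)-1-hydroxy-3-methylbut-3-en-1-yl]-3-methylcyclopentan-1-one
Conditions: [(Ph3P)CuH]6 (0.4 equiv), H2O (5 equiv), toluene, rt
Reagents that add atoms: none
Why: copper hydride conjugate reduction saturates only the enone alkene and leaves the isolated 1,1-disubstituted alkene, the acetal and both new stereocentres alone, because the copper enolate forms on the side of the carbonyl away from C3a.

Step 8
Reactants: 16 (2S,3S)-3-(dimethoxymethyl)-2-[(1R)-1-hydroxy-3-methylbut-3-en-1-yl]-3-methylcyclopentan-1-one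
Product: 17 (1R,2S,3S)-3-(dimethoxymethyl)-2-[(1R)-1-hydroxy-3-methylbut-3-en-1-yl]-3-methyl-1-(propan-2-yl)cyclopentan-1-ol
Conditions: iPrMgCl, CeCl3 (anhydrous), THF, −78 to −40 °C (4 equiv each); aq. NH4Cl
Reagents that add atoms: isopropylmagnesium chloride, CC(C)[Mg]Cl
Why: organocerium 1,2-addition suppresses enolization and β-hydride reduction, and the nucleophile should add to the ketone face anti to the C3a side chain (held in a chelate through its alkoxide), which places the tertiary hydroxyl cis to that side chain.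

Step 9
Reactants: 18 vanillic acid
Product: 20 4-[(tert-butyldimethylsilyl)oxy]-3-methoxybenzoic acid, via bis-silyl ester 19 (not isolated)
Conditions: tBuMe2SiCl (2.5 equiv), imidazole, DMF, rt; then K2CO3, THF/MeOH/H2O, rt; acidify to pH 4
Reagents that add atoms: tert-butyldimethylsilyl chloride, CC(C)(C)[Si](C)(C)Cl
Why: exhaustive silylation followed by selective hydrolysis of the labile silyl ester is the standard way to mask the phenol of a hydroxybenzoic acid as its aryl silyl ether.

Step 10
Reactants: 17 (1R,2S,3S)-3-(dimethoxymethyl)-2-[(1R)-1-hydroxy-3-methylbut-3-en-1-yl]-3-methyl-1-(propan-2-yl)cyclopentan-1-ol; 20 4-[(tert-butyldimethylsilyl)oxy]-3-methoxybenzoic acid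
Product: 22 (1R)-1-[(1S,2S,5R)-2-(dimethoxymethyl)-5-hydroxy-2-methyl-5-(propan-2-yl)cyclopentyl]-3-methylbut-3-en-1-yl 4-[(tert-butyldimethylsilyl)oxy]-3-methoxybenzoate, via mixed anhydride 21 (not isolated)
Conditions: 20, 2,4,6-trichlorobenzoyl chloride, Et3N, THF, rt; then 17, DMAP, toluene, rt to 40 °C
Reagents that add atoms: none
Why: Yamaguchi esterification acylates the secondary C4 hydroxyl with retention while the tertiary hydroxyl is too hindered to react, and the aroyl group also protects C4–OH through the next three steps.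

Step 11
Reactants: 22 (1R)-1-[(1S,2S,5R)-2-(dimethoxymethyl)-5-hydroxy-2-methyl-5-(propan-2-yl)cyclopentyl]-3-methylbut-3-en-1-yl 4-[(tert-butyldimethylsilyl)oxy]-3-methoxybenzoate
Product: 23 (1R)-1-[(1S,2S,5R)-2-formyl-5-hydroxy-2-methyl-5-(propan-2-yl)cyclopentyl]-3-methylbut-3-en-1-yl 4-[(tert-butyldimethylsilyl)oxy]-3-methoxybenzoate
Conditions: PPTS (0.3 equiv), acetone/H2O (9:1), 50 °C
Reagents that add atoms: water, O
Why: mild acid-catalysed acetal hydrolysis frees the non-enolizable aldehyde without harming the aryl silyl ether, the ester or the tertiary alcohol, and no lactol can form because the tertiary hydroxyl is trans to the aldehyde on the ring.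

Step 12
Reactants: 23 (1R)-1-[(1S,2S,5R)-2-formyl-5-hydroxy-2-methyl-5-(propan-2-yl)cyclopentyl]-3-methylbut-3-en-1-yl 4-[(tert-butyldimethylsilyl)oxy]-3-methoxybenzoate
Product: 24 (3R,3aS,4R,8aS)-3,8-dihydroxy-8a-methyl-6-methylidene-3-(propan-2-yl)decahydroazulen-4-yl 4-[(tert-butyldimethylsilyl)oxy]-3-methoxybenzoate (both C8 epimers)
Conditions: Me2AlCl (3 equiv), CH2Cl2 (0.01 M), −78 to 0 °C
Reagents that add atoms: none
Why: Me2AlCl activates the aldehyde, which sits on the quaternary C8a and so can neither enolize nor epimerize, and the terminal carbon of the 1,1-disubstituted alkene attacks the carbonyl carbon while an allylic hydrogen of the methyl group passes to oxygen through a six-membered transition state. The closest known reaction is the Me2AlCl-promoted type 2 intramolecular carbonyl-ene (Prins-type) cyclization of aldehydes carrying a 2-substituted allyl unit, which is established for six- and seven-membered rings. The seven-membered ring is closed by a 7-exo-trig attack at the carbonyl with both alkene carbons ending inside the ring (endo with respect to the ene, since the tether is on its central carbon), and it is trans-fused because aldehyde and side chain are already trans on the cyclopentane. The only new stereocentre is the C8 carbinol, which the cyclic ene transition state would set, but it is left uncontrolled on purpose because step 13 oxidizes it. The step needs regioselectivity for the alkene terminus, secured by the polarization of the alkene (attack through the inner carbon would need a primary cation), and hydrogen transfer in place of capture of a tertiary cation by chloride, the ester carbonyl or the aluminium alkoxide, which the concerted, proton-scavenging conditions at low temperature and high dilution should secure. About three equivalents of Me2AlCl are used because the tertiary hydroxyl and the ester each tie up one, and the alternative ene isomer with the alkene in the ring would converge on the same enone in step 13.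

Step 13
Reactants: 24 (3R,3aS,4R,8aS)-3,8-dihydroxy-8a-methyl-6-methylidene-3-(propan-2-yl)decahydroazulen-4-yl 4-[(tert-butyldimethylsilyl)oxy]-3-methoxybenzoate
Product: 26 (3R,3aS,4R,8aS)-3-hydroxy-6,8a-dimethyl-8-oxo-3-(propan-2-yl)-1,2,3,3a,4,5,8,8a-octahydroazulen-4-yl 4-[(tert-butyldimethylsilyl)oxy]-3-methoxybenzoate, via exocyclic enone 25 (not isolated)
Conditions: Dess–Martin periodinane, NaHCO3, CH2Cl2, 0 °C to rt; aq. Na2S2O3 wash; then DBU (0.2 equiv), CH2Cl2, 0 °C
Reagents that add atoms: none
Why: Dess–Martin oxidation converts the secondary carbinol (the tertiary one is inert) into a ketone that can enolize on one side only, and base-catalysed alkene migration through the dienolate moves the exocyclic alkene into conjugation to give the trisubstituted enone, the thermodynamic isomer.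

Step 14
Reactants: 26 (3R,3aS,4R,8aS)-3-hydroxy-6,8a-dimethyl-8-oxo-3-(propan-2-yl)-1,2,3,3a,4,5,8,8a-octahydroazulen-4-yl 4-[(tert-butyldimethylsilyl)oxy]-3-methoxybenzoate
Product: 27 (3R,3aS,4R,8aS)-3-hydroxy-6,8a-dimethyl-8-oxo-3-(propan-2-yl)-1,2,3,3a,4,5,8,8a-octahydroazulen-4-yl 4-hydroxy-3-methoxybenzoate
Conditions: Bu4NF, AcOH (1:1), THF, 0 °C
Reagents that add atoms: none
Why: buffered fluoride desilylation cleaves only the aryl silyl ether, the acetic acid keeping the medium from becoming basic enough to expel the aroyloxy group from the enone.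

**Compound list**

1 | 3-methylcyclopent-2-en-1-one | CC1=CC(=O)CC1 | starting material
2 | ethynyltrimethylsilane | C#C[Si](C)(C)C | starting material
3 | diisobutyl[1-(trimethylsilyl)ethenyl]aluminium | C=C([Si](C)(C)C)[Al](CC(C)C)CC(C)C | intermediate
4 | diisobutylaluminium enolate of 5 (enolate toward the quaternary carbon) | CC(C)C[Al](CC(C)C)OC1=C[C@@](C)(C(=C)[Si](C)(C)C)CC1 | intermediate
5 | (S)-3-methyl-3-[1-(trimethylsilyl)ethenyl]cyclopentan-1-one | O=C1C[C@@](C)(C(=C)[Si](C)(C)C)CC1 | intermediate
6 | (S)-3-ethenyl-3-methylcyclopentan-1-one | O=C1C[C@@](C)(C=C)CC1 | intermediate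
7 | (S)-1-methyl-3-oxocyclopentane-1-carbaldehyde | O=C1C[C@@](C)(C=O)CC1 | intermediate
8 | (S)-3-(dimethoxymethyl)-3-methylcyclopentan-1-one | O=C1C[C@@](C)(C(OC)OC)CC1 | intermediate
9 | lithium enolate of 8 (enolate away from the quaternary carbon) | [Li]OC1=CC[C@](C)(C(OC)OC)C1 | intermediate
10 | (R)-4-(dimethoxymethyl)-4-methylcyclopent-2-en-1-one | O=C1C[C@@](C)(C(OC)OC)C=C1 | intermediate
11 | 3-methylbut-3-en-1-ol | CC(=C)CCO | starting material
12 | 3-methylbut-3-enal | CC(=C)CC=O | intermediate
13 | lithium dienolate of 10 | [Li]OC1=C[C@@](C)(C(OC)OC)C=C1 | intermediate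
14 | triisopropoxytitanium dienolate of 10 | CC(C)O[Ti](OC(C)C)(OC(C)C)OC1=C[C@@](C)(C(OC)OC)C=C1 | intermediate
15 | (4S,5S)-4-(dimethoxymethyl)-5-[(1R)-1-hydroxy-3-methylbut-3-en-1-yl]-4-methylcyclopent-2-en-1-one | O=C1[C@H]([C@H](O)CC(C)=C)[C@@](C)(C(OC)OC)C=C1 | intermediate
16 | (2S,3S)-3-(dimethoxymethyl)-2-[(1R)-1-hydroxy-3-methylbut-3-en-1-yl]-3-methylcyclopentan-1-one | O=C1[C@H]([C@H](O)CC(C)=C)[C@@](C)(C(OC)OC)CC1 | intermediate
17 | (1R,2S,3S)-3-(dimethoxymethyl)-2-[(1R)-1-hydroxy-3-methylbut-3-en-1-yl]-3-methyl-1-(propan-2-yl)cyclopentan-1-ol | CC(C)[C@]1(O)CC[C@](C)(C(OC)OC)[C@H]1[C@H](O)CC(C)=C | intermediate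
18 | vanillic acid (4-hydroxy-3-methoxybenzoic acid) | COc1cc(C(=O)O)ccc1O | starting material
19 | tert-butyldimethylsilyl 4-[(tert-butyldimethylsilyl)oxy]-3-methoxybenzoate | COc1cc(C(=O)O[Si](C)(C)C(C)(C)C)ccc1O[Si](C)(C)C(C)(C)C | intermediate
20 | 4-[(tert-butyldimethylsilyl)oxy]-3-methoxybenzoic acid | COc1cc(C(=O)O)ccc1O[Si](C)(C)C(C)(C)C | intermediate
21 | 4-[(tert-butyldimethylsilyl)oxy]-3-methoxybenzoic 2,4,6-trichlorobenzoic anhydride | COc1cc(C(=O)OC(=O)c2c(Cl)cc(Cl)cc2Cl)ccc1O[Si](C)(C)C(C)(C)C | intermediate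
22 | (1R)-1-[(1S,2S,5R)-2-(dimethoxymethyl)-5-hydroxy-2-methyl-5-(propan-2-yl)cyclopentyl]-3-methylbut-3-en-1-yl 4-[(tert-butyldimethylsilyl)oxy]-3-methoxybenzoate | CC(C)[C@]1(O)CC[C@](C)(C(OC)OC)[C@H]1[C@H](OC(=O)c2ccc(O[Si](C)(C)C(C)(C)C)c(OC)c2)CC(C)=C | intermediate
23 | (1R)-1-[(1S,2S,5R)-2-formyl-5-hydroxy-2-methyl-5-(propan-2-yl)cyclopentyl]-3-methylbut-3-en-1-yl 4-[(tert-butyldimethylsilyl)oxy]-3-methoxybenzoate | CC(C)[C@]1(O)CC[C@](C)(C=O)[C@H]1[C@H](OC(=O)c2ccc(O[Si](C)(C)C(C)(C)C)c(OC)c2)CC(C)=C | intermediate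
24 | (3R,3aS,4R,8aS)-3,8-dihydroxy-8a-methyl-6-methylidene-3-(propan-2-yl)decahydroazulen-4-yl 4-[(tert-butyldimethylsilyl)oxy]-3-methoxybenzoate, both C8 epimers | CC(C)[C@]1(O)CC[C@]2(C)C(O)CC(=C)C[C@@H](OC(=O)c3ccc(O[Si](C)(C)C(C)(C)C)c(OC)c3)[C@@H]12 | intermediate
25 | (3R,3aS,4R,8aS)-3-hydroxy-8a-methyl-6-methylidene-8-oxo-3-(propan-2-yl)decahydroazulen-4-yl 4-[(tert-butyldimethylsilyl)oxy]-3-methoxybenzoate | CC(C)[C@]1(O)CC[C@]2(C)C(=O)CC(=C)C[C@@H](OC(=O)c3ccc(O[Si](C)(C)C(C)(C)C)c(OC)c3)[C@@H]12 | intermediate
26 | (3R,3aS,4R,8aS)-3-hydroxy-6,8a-dimethyl-8-oxo-3-(propan-2-yl)-1,2,3,3a,4,5,8,8a-octahydroazulen-4-yl 4-[(tert-butyldimethylsilyl)oxy]-3-methoxybenzoate | CC(C)[C@]1(O)CC[C@]2(C)C(=O)C=C(C)C[C@@H](OC(=O)c3ccc(O[Si](C)(C)C(C)(C)C)c(OC)c3)[C@@H]12 | intermediate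
27 | (3R,3aS,4R,8aS)-3-hydroxy-6,8a-dimethyl-8-oxo-3-(propan-2-yl)-1,2,3,3a,4,5,8,8a-octahydroazulen-4-yl 4-hydroxy-3-methoxybenzoate | COc1cc(C(=O)O[C@@H]2CC(C)=CC(=O)[C@@]3(C)CC[C@@](O)(C(C)C)[C@H]23)ccc1O | target

**Step count and risks**

Total step count: 14. Longest linear sequence: 12 (steps 1–4, 6–8, 10–14).

Three steps most likely to fail:

1. Step 6. The aldol addition may lose its syn preference (a closed chair transition state taking over from the one that gives the syn product), or the enolate may deprotonate the doubly activated aldehyde instead of adding to it. Fallback (substrate-directed reduction in place of a reagent-controlled aldol): set out from 10 and 12 and run the aldol through the plain lithium dienolate 13, without regard to the carbinol configuration, to the carbinol-epimeric enone aldols F1. Reduce the enone alkene as in step 7 to the carbinol-epimeric ketols F2, and add the isopropyl group as in step 8 to the carbinol-epimeric diols F3. Dess–Martin periodinane then oxidizes only the secondary alcohol to the single β-hydroxy ketone F4. A Narasaka–Prasad reduction (Et2BOMe, NaBH4, THF/MeOH, −78 °C) follows, in which hydride attacks the boron chelate between the tertiary hydroxyl and the ketone on the face turned away from the methyl group of the quaternary carbon. This should give 17, where the route is rejoined.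

2. Step 12. The ene pathway may give way to stepwise cationic chemistry (capture of a tertiary cation by chloride, the ester carbonyl or the aluminium alkoxide) or to intermolecular reaction, because the trans-fused seven-membered transition state is strained. Fallback (an allylsilane as a stronger, regiodefined π-nucleophile; intramolecular Hosomi–Sakurai reaction): set out from 11, whose dianion (nBuLi, TMEDA) is silylated with Me3SiCl to the C,O-bis-silyl compound F5. This is hydrolysed on work-up to 3-[(trimethylsilyl)methyl]but-3-en-1-ol F6 and oxidized as in step 5 to the aldehyde F7. F7 replaces 12 in step 6 (with 10) to give the aldol F8, which is taken through steps 7, 8, 10 and 11 as the ketone F9, the diol F10, the ester F11 and the aldehyde F12. BF3·OEt2 (CH2Cl2, −78 °C) then closes the same C7–C8 bond by attack of the allylsilane terminus on the aldehyde with loss of the silyl group and delivers 24, where the route is rejoined.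

3. Step 8. Enolization or retro-aldol cleavage of the β-hydroxy ketone, and hydride transfer from the branched reagent, may outrun addition. Fallback (an sp2 nucleophile followed by directed hydrogenation): set out from 16 and add isopropenylmagnesium bromide/CeCl3, which cannot transfer a β-hydride and is less hindered, to obtain the isopropenyl diol F13. Esterify with 20 as in step 10 to the isopropenyl ester F14. Hydroxyl-directed hydrogenation with [Rh(nbd)(dppb)]BF4 and H2 in CH2Cl2, steered by the tertiary allylic hydroxyl, should saturate the isopropenyl group faster than the remote methallyl alkene and gives 22, where the route is rejoined.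

Further compounds
F1 | step 6 | (4S,5S)-4-(dimethoxymethyl)-5-[(1RS)-1-hydroxy-3-methylbut-3-en-1-yl]-4-methylcyclopent-2-en-1-one (carbinol epimers) | O=C1[C@H](C(O)CC(C)=C)[C@@](C)(C(OC)OC)C=C1
F2 | step 6 | (2S,3S)-3-(dimethoxymethyl)-2-[(1RS)-1-hydroxy-3-methylbut-3-en-1-yl]-3-methylcyclopentan-1-one (carbinol epimers) | O=C1[C@H](C(O)CC(C)=C)[C@@](C)(C(OC)OC)CC1
F3 | step 6 | (1R,2S,3S)-3-(dimethoxymethyl)-2-[(1RS)-1-hydroxy-3-methylbut-3-en-1-yl]-3-methyl-1-(propan-2-yl)cyclopentan-1-ol (carbinol epimers) | CC(C)[C@]1(O)CC[C@](C)(C(OC)OC)[C@H]1C(O)CC(C)=C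
F4 | step 6 | 1-[(1R,2S,5R)-2-(dimethoxymethyl)-5-hydroxy-2-methyl-5-(propan-2-yl)cyclopentyl]-3-methylbut-3-en-1-one | CC(C)[C@]1(O)CC[C@](C)(C(OC)OC)[C@H]1C(=O)CC(C)=C
F5 | step 12 | trimethyl({3-[(trimethylsilyl)methyl]but-3-en-1-yl}oxy)silane | C=C(C[Si](C)(C)C)CCO[Si](C)(C)C
F6 | step 12 | 3-[(trimethylsilyl)methyl]but-3-en-1-ol | C=C(C[Si](C)(C)C)CCO
F7 | step 12 | 3-[(trimethylsilyl)methyl]but-3-enal | C=C(C[Si](C)(C)C)CC=O
F8 | step 12 | (4S,5S)-4-(dimethoxymethyl)-5-{(1R)-1-hydroxy-3-[(trimethylsilyl)methyl]but-3-en-1-yl}-4-methylcyclopent-2-en-1-one | O=C1[C@H]([C@H](O)CC(=C)C[Si](C)(C)C)[C@@](C)(C(OC)OC)C=C1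
F9 | step 12 | (2S,3S)-3-(dimethoxymethyl)-2-{(1R)-1-hydroxy-3-[(trimethylsilyl)methyl]but-3-en-1-yl}-3-methylcyclopentan-1-one | O=C1[C@H]([C@H](O)CC(=C)C[Si](C)(C)C)[C@@](C)(C(OC)OC)CC1
F10 | step 12 | (1R,2S,3S)-3-(dimethoxymethyl)-2-{(1R)-1-hydroxy-3-[(trimethylsilyl)methyl]but-3-en-1-yl}-3-methyl-1-(propan-2-yl)cyclopentan-1-ol | CC(C)[C@]1(O)CC[C@](C)(C(OC)OC)[C@H]1[C@H](O)CC(=C)C[Si](C)(C)C
F11 | step 12 | (1R)-1-[(1S,2S,5R)-2-(dimethoxymethyl)-5-hydroxy-2-methyl-5-(propan-2-yl)cyclopentyl]-3-[(trimethylsilyl)methyl]but-3-en-1-yl 4-[(tert-butyldimethylsilyl)oxy]-3-methoxybenzoate | CC(C)[C@]1(O)CC[C@](C)(C(OC)OC)[C@H]1[C@H](OC(=O)c2ccc(O[Si](C)(C)C(C)(C)C)c(OC)c2)CC(=C)C[Si](C)(C)C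
F12 | step 12 | (1R)-1-[(1S,2S,5R)-2-formyl-5-hydroxy-2-methyl-5-(propan-2-yl)cyclopentyl]-3-[(trimethylsilyl)methyl]but-3-en-1-yl 4-[(tert-butyldimethylsilyl)oxy]-3-methoxybenzoate | CC(C)[C@]1(O)CC[C@](C)(C=O)[C@H]1[C@H](OC(=O)c2ccc(O[Si](C)(C)C(C)(C)C)c(OC)c2)CC(=C)C[Si](C)(C)C
F13 | step 8 | (1S,2S,3S)-3-(dimethoxymethyl)-2-[(1R)-1-hydroxy-3-methylbut-3-en-1-yl]-3-methyl-1-(prop-1-en-2-yl)cyclopentan-1-ol | CC(=C)[C@]1(O)CC[C@](C)(C(OC)OC)[C@H]1[C@H](O)CC(C)=C
F14 | step 8 | (1R)-1-[(1S,2S,5S)-2-(dimethoxymethyl)-5-hydroxy-2-methyl-5-(prop-1-en-2-yl)cyclopentyl]-3-methylbut-3-en-1-yl 4-[(tert-butyldimethylsilyl)oxy]-3-methoxybenzoate | CC(=C)[C@]1(O)CC[C@](C)(C(OC)OC)[C@H]1[C@H](OC(=O)c2ccc(O[Si](C)(C)C(C)(C)C)c(OC)c2)CC(C)=C
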